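Everything rests on cutting both pyranones (ring C of each flavone) at O1–C8a. The feature exploited: in each ring A, C8a is ortho to the acyl-bearing C4a and meta to the C5 and C7 oxygens. A fluorine placed there is therefore activated by the ketone and not deactivated by the ethers. In the 7-methoxy unit, C8a is also the neighbour of the arylated C8. One base treatment of a biaryl bis[1-(2-fluoroaryl)-1,3-diketone] forms both C–O bonds and both rings, and the F/aryl/OMe sequence fixes the 8-linkage. The precursor carries four isopropyl and two methyl ethers; BCl3 finally removes all but 7-OMe.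

Key step: step 11

Remark on numbering: unit 1 is the 5,7-dihydroxyflavone whose ring B carries the biaryl bond at C3'. Unit 2 is the 7-methoxyflavone linked through C8. Flavone numbering is used for the future positions.
Assumption: the target SMILES has no axial descriptor, so the C8–C3' axis is treated as undefined and no stereocentre has to be set. The 1,3-diketones are drawn as diketo forms although they should exist largely as chelated enols. The boron aryloxides present before hydrolysis in step 12 are written in their simplest form, ArOBCl2.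

Step 1
Reactants: 1 1-fluoro-3,5-dimethoxybenzene
Product: 2 1-(2-fluoro-4,6-dimethoxyphenyl)ethan-1-one
Conditions: AcOH (1.2 equiv), (CF3CO)2O (2.5 equiv), H3PO4 (cat.), CH2Cl2, 0 °C to rt
Reagents that add atoms: acetic acid, CC(=O)O
Why: Friedel–Crafts acylation by acetyl trifluoroacetate formed in the flask: the carbon between F and OMe (para to the second OMe, flanked by the small fluorine) should be acylated in preference to the crowded carbon between the two methoxy groups, and the metal-free acid medium leaves the methyl ethers intact.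

Step 2
Reactants: 2 1-(2-fluoro-4,6-dimethoxyphenyl)ethan-1-one
Product: 3 1-(2-fluoro-3-iodo-4,6-dimethoxyphenyl)ethan-1-one
Conditions: NIS (1.05 equiv), TFA (0.3 equiv), MeCN, rt, dark
Reagents that add atoms: N-iodosuccinimide, O=C1CCC(=O)N1I
Why: Electrophilic aromatic iodination with acid-activated NIS: C3 is para to the 6-OMe, ortho to the 4-OMe and flanked only by fluorine, whereas C5 is boxed in by two methoxy groups, so iodine should mark the future C8 directly beside the C–F carbon, a placement that ring metalation of 1 would not guarantee because the position between the two methoxy groups competes there.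

Step 3
Reactants: 4 methyl 3-bromo-4-hydroxybenzoate
Product: 5 methyl 3-bromo-4-isopropoxybenzoate
Conditions: 2-bromopropane (1.5 equiv), K2CO3 (2 equiv), DMF, 60 °C
Reagents that add atoms: 2-bromopropane, CC(C)Br
Why: Williamson ether synthesis on the acidic phenol; the isopropyl ether withstands palladium catalysis, amide bases and hot carbonate and is later removed by BCl3.

Step 4
Reactants: 5 methyl 3-bromo-4-isopropoxybenzoate
Product: 6 methyl 4-isopropoxy-3-(4,4,5,5-tetramethyl-1,3,2-dioxaborolan-2-yl)benzoate
Conditions: B2pin2 (1.2 equiv), Pd(dppf)Cl2 (3 mol %), KOAc (3 equiv), 1,4-dioxane, 90 °C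
Reagents that add atoms: bis(pinacolato)diboron, CC1(C)OB(OC1(C)C)B1OC(C)(C)C(C)(C)O1
Why: Miyaura borylation of the aryl bromide; boron is placed on the benzoate ring because an arylboron reagent flanked by F and OMe on the electron-rich ring would be prone to protodeboronation.

Step 5
Reactants: 3 1-(2-fluoro-3-iodo-4,6-dimethoxyphenyl)ethan-1-one; 6 methyl 4-isopropoxy-3-(4,4,5,5-tetramethyl-1,3,2-dioxaborolan-2-yl)benzoate
Product: 7 methyl 3-(3-acetyl-2-fluoro-4,6-dimethoxyphenyl)-4-isopropoxybenzoate
Conditions: Pd(OAc)2 (3 mol %), SPhos (6 mol %), K3PO4 (3 equiv), toluene/H2O 10:1, 90 °C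
Reagents that add atoms: none
Why: Suzuki–Miyaura coupling in which the bulky, electron-rich SPhos ligand supports oxidative addition to the hindered iodide and formation of a biaryl with three ortho substituents, while C–F, ketone and ester are left alone by aqueous phosphate.

Step 6
Reactants: 8 4-isopropoxybenzoic acid
Product: 9 4-isopropoxybenzoyl chloride
Conditions: (COCl)2 (1.3 equiv), DMF (cat.), CH2Cl2, 0 °C to rt; concentrated and used crude
Reagents that add atoms: oxalyl chloride, O=C(Cl)C(=O)Cl
Why: Acid chloride formation through the catalytic Vilsmeier-type chloroiminium salt; a chloride is chosen so that the next acylation can run at −78 °C.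

Step 7
Reactants: 7 methyl 3-(3-acetyl-2-fluoro-4,6-dimethoxyphenyl)-4-isopropoxybenzoate; 9 4-isopropoxybenzoyl chloride
Product: 11 methyl 3-{2-fluoro-4,6-dimethoxy-3-[3-(4-isopropoxyphenyl)-3-oxopropanoyl]phenyl}-4-isopropoxybenzoate, via lithium enolate 10 (not isolated)
Conditions: LiHMDS (2.2 equiv), THF, −78 °C, 45 min; then 9 (1.05 equiv), −78 to −20 °C; 1 M HCl
Reagents that add atoms: none
Why: Crossed Claisen-type C-acylation of a kinetic lithium enolate with an acid chloride: at −78 °C the chloride reacts at once while the methyl 4-alkoxybenzoate in the same molecule is far too weak an acceptor, so self-condensation of the keto ester is avoided, and the second equivalent of base takes up the acidic proton of the new diketone.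

Step 8
Reactants: 12 1,3,5-trifluorobenzene
Product: 14 1-fluoro-3,5-diisopropoxybenzene, via 1,3-difluoro-5-isopropoxybenzene 13 (not isolated)
Conditions: NaOiPr (2.3 equiv), NMP, rt then 110 °C, sealed tube
Reagents that add atoms: sodium isopropoxide, CC(C)[O-].[Na+]
Why: Twofold SNAr on a ring activated only by the inductive pull of the meta fluorines; each alkoxide that enters slows the next displacement, so with about two equivalents of isopropoxide the reaction should stop at the monofluoride.

Step 9
Reactants: 14 1-fluoro-3,5-diisopropoxybenzene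
Product: 15 1-(2-fluoro-4,6-diisopropoxyphenyl)ethan-1-one
Conditions: AcOH (1.2 equiv), (CF3CO)2O (2.5 equiv), H3PO4 (cat.), CH2Cl2, 0 °C to rt
Reagents that add atoms: acetic acid, CC(=O)O
Why: Friedel–Crafts acylation as in step 1; the bulky isopropoxy groups shield the carbon between them, so the acetyl group should enter beside fluorine, and the absence of a metal Lewis acid protects the isopropyl ethers, in particular the one that ends up ortho to the ketone.

Step 10
Reactants: 11 methyl 3-{2-fluoro-4,6-dimethoxy-3-[3-(4-isopropoxyphenyl)-3-oxopropanoyl]phenyl}-4-isopropoxybenzoate; 15 1-(2-fluoro-4,6-diisopropoxyphenyl)ethan-1-one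
Product: 18 1-{3-[5-(3-(2-fluoro-4,6-diisopropoxyphenyl)-3-oxopropanoyl)-2-isopropoxyphenyl]-2-fluoro-4,6-dimethoxyphenyl}-3-(4-isopropoxyphenyl)propane-1,3-dione, via lithium enolate of the acetophenone 16 (not isolated), via lithium diketonate of the ester 17 (not isolated)
Conditions: 15 (1.5 equiv), LiHMDS (4 equiv), THF, −78 °C; then 11, −78 °C to rt; 1 M HCl
Reagents that add atoms: none
Why: Crossed Claisen condensation: the diketone already present is stored as its inert lithium chelate 17, so the methyl ester is the only acceptor left for enolate 16, deprotonation of the new diketone drives the equilibrium, and tightly bound lithium enolates in THF should not yet displace fluoride.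

Step 11
Reactants: 18 the bis(2-fluoroaryl 1,3-diketone) of step 10
Product: 21 8-[5-(5,7-diisopropoxy-4-oxo-4H-chromen-2-yl)-2-isopropoxyphenyl]-2-(4-isopropoxyphenyl)-5,7-dimethoxy-4H-chromen-4-one, via dicesium bis-enolate 19 (not isolated), via monocyclised cesium enolate 20 (not isolated)
Conditions: Cs2CO3 (5 equiv), 4 Å MS, dry DMF (0.03 M), 100–120 °C, N2
Reagents that add atoms: none
Why: Cs2CO3 deprotonates both diketones to the Z-configured cesium enolates 19, and in each the oxygen on the future C2 adds to the C–F carbon (future C8a) while the incoming charge passes through C4a into the C4 carbonyl, after which fluoride leaves (addition–elimination SNAr through a Meisenheimer-type adduct). The reaction type is the known base-mediated, metal-free intramolecular O-arylation of 1-(2-haloaryl)-1,3-diketones to flavones, run here twice in one molecule, probably first at the less crowded unit 1 (20) and then at unit 2. Each pyranone closes in a six-membered mode that is 6-endo-trig when counted on the C4a=C8a bond that relays the charge to the ketone (it reads 6-exo-trig only on the other Kekulé form), that is, a vinylogous oxa-Michael addition followed by elimination. No stereocentre is created. The selectivities needed are O- over C-arylation, fluoride over alkoxide as leaving group and intra- over intermolecular attack: C3 or the C4 oxygen could only form four-membered rings, each ring A holds one fluorine ortho to its acyl group while the other ortho position carries a far poorer alkoxide leaving group, and dilution favours ring closure. The C5 and C7 ethers stand meta to C8a and do not push electron density onto the attacked carbon, and because the fluorine of unit 2 sits between the acyl-bearing carbon and the arylated carbon, closure can only give the 8-aryl flavone.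

Step 12
Reactants: 21 protected target
Product: 23 target, via pentakis(dichloroboryl) ether 22 (not isolated)
Conditions: BCl3 (1 M in CH2Cl2, 15 equiv), CH2Cl2, −78 °C to rt; then ice-cold 1 M HCl/THF
Reagents that add atoms: none
Why: Lewis-acid dealkylation of aryl ethers: BCl3 readily ionises the four secondary isopropyl ethers and cleaves the 5-OMe of unit 2 because boron is held in a six-membered chelate between O5 and the C4 carbonyl, whereas the unchelated primary 7-OMe should be inert at or below room temperature.

Compound list
1 | 1-fluoro-3,5-dimethoxybenzene | COc1cc(F)cc(OC)c1 | starting material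
2 | 1-(2-fluoro-4,6-dimethoxyphenyl)ethan-1-one | CC(=O)c1c(F)cc(OC)cc1OC | intermediate
3 | 1-(2-fluoro-3-iodo-4,6-dimethoxyphenyl)ethan-1-one | CC(=O)c1c(F)c(I)c(OC)cc1OC | intermediate
4 | methyl 3-bromo-4-hydroxybenzoate | COC(=O)c1ccc(O)c(Br)c1 | starting material
5 | methyl 3-bromo-4-isopropoxybenzoate | COC(=O)c1ccc(OC(C)C)c(Br)c1 | intermediate
6 | methyl 4-isopropoxy-3-(4,4,5,5-tetramethyl-1,3,2-dioxaborolan-2-yl)benzoate | COC(=O)c1ccc(OC(C)C)c(B2OC(C)(C)C(C)(C)O2)c1 | intermediate
7 | methyl 3-(3-acetyl-2-fluoro-4,6-dimethoxyphenyl)-4-isopropoxybenzoate | COC(=O)c1ccc(OC(C)C)c(-c2c(F)c(C(C)=O)c(OC)cc2OC)c1 | intermediate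
8 | 4-isopropoxybenzoic acid | CC(C)Oc1ccc(C(=O)O)cc1 | starting material
9 | 4-isopropoxybenzoyl chloride | CC(C)Oc1ccc(C(=O)Cl)cc1 | intermediate
10 | lithium enolate of the acetyl group of 7 (formed in the flask) | [Li+].[O-]C(=C)c1c(F)c(-c2cc(C(=O)OC)ccc2OC(C)C)c(OC)cc1OC | intermediate
11 | methyl 3-{2-fluoro-4,6-dimethoxy-3-[3-(4-isopropoxyphenyl)-3-oxopropanoyl]phenyl}-4-isopropoxybenzoate | COC(=O)c1ccc(OC(C)C)c(-c2c(F)c(C(=O)CC(=O)c3ccc(OC(C)C)cc3)c(OC)cc2OC)c1 | intermediate
12 | 1,3,5-trifluorobenzene | Fc1cc(F)cc(F)c1 | starting material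
13 | 1,3-difluoro-5-isopropoxybenzene (formed in the flask) | CC(C)Oc1cc(F)cc(F)c1 | intermediate
14 | 1-fluoro-3,5-diisopropoxybenzene | CC(C)Oc1cc(F)cc(OC(C)C)c1 | intermediate
15 | 1-(2-fluoro-4,6-diisopropoxyphenyl)ethan-1-one | CC(=O)c1c(F)cc(OC(C)C)cc1OC(C)C | intermediate
16 | lithium enolate of 15 (formed in the flask) | [Li+].[O-]C(=C)c1c(F)cc(OC(C)C)cc1OC(C)C | intermediate
17 | lithium (Z)-diketonate of 11 (formed in the flask) | [Li+].COC(=O)c1ccc(OC(C)C)c(-c2c(F)c(C(=O)/C=C(\[O-])c3ccc(OC(C)C)cc3)c(OC)cc2OC)c1 | intermediate
18 | bis(1,3-diketone) with fluorine on the future C8a of both ring A units (name as in step 10) | O=C(CC(=O)c1ccc(OC(C)C)cc1)c1c(OC)cc(OC)c(-c2cc(ccc2OC(C)C)C(=O)CC(=O)c2c(F)cc(OC(C)C)cc2OC(C)C)c1F | intermediate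
19 | dicesium (Z,Z)-bis-enolate of 18 (formed in the flask) | [Cs+].[Cs+].[O-]/C(=C\C(=O)c1c(OC)cc(OC)c(-c2cc(ccc2OC(C)C)/C([O-])=C/C(=O)c2c(F)cc(OC(C)C)cc2OC(C)C)c1F)c1ccc(OC(C)C)cc1 | intermediate
20 | cesium (Z)-enolate with the unit 1 pyranone closed and the unit 2 fluoro diketone still open (formed in the flask) | [Cs+].[O-]/C(=C\C(=O)c1c(OC)cc(OC)c(-c2cc(-c3cc(=O)c4c(OC(C)C)cc(OC(C)C)cc4o3)ccc2OC(C)C)c1F)c1ccc(OC(C)C)cc1 | intermediate
21 | 8-[5-(5,7-diisopropoxy-4-oxo-4H-chromen-2-yl)-2-isopropoxyphenyl]-2-(4-isopropoxyphenyl)-5,7-dimethoxy-4H-chromen-4-one | COc1cc(OC)c2c(=O)cc(-c3ccc(OC(C)C)cc3)oc2c1-c1cc(-c2cc(=O)c3c(OC(C)C)cc(OC(C)C)cc3o2)ccc1OC(C)C | intermediate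
22 | target with all five phenolic oxygens as ArO–BCl2 (formed in the flask) | COc1cc(OB(Cl)Cl)c2c(=O)cc(-c3ccc(OB(Cl)Cl)cc3)oc2c1-c1cc(-c2cc(=O)c3c(OB(Cl)Cl)cc(OB(Cl)Cl)cc3o2)ccc1OB(Cl)Cl | intermediate
23 | 8-[5-(5,7-dihydroxy-4-oxo-4H-chromen-2-yl)-2-hydroxyphenyl]-5-hydroxy-2-(4-hydroxyphenyl)-7-methoxy-4H-chromen-4-one | COc1cc(O)c2c(=O)cc(-c3ccc(O)cc3)oc2c1-c1cc(-c2cc(=O)c3c(O)cc(O)cc3o2)ccc1O | target

Total step count: 12.
Longest linear sequence: 7 steps (3, 4, 5, 7, 10, 11, 12). The branch through steps 1 and 2 is equally long.

Steps most likely to fail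

1. Step 11, the double ring closure.
- What may go wrong: the two ethers ortho and para to each acyl carbon, together with enolisation, weaken the activating ketone. The reaction may therefore stall after the first closure at the crowded C–F carbon of unit 2. At the temperature then needed, traces of water or dimethylamine from DMF may cleave the diketones by retro-Claisen fragmentation.
- Fallback, from 11 back to 21: the simultaneous closure is given up for a stepwise one. Compound 11 alone is heated with Cs2CO3 in DMF. This closes the hindered unit 2 pyranone early, on a monoanion with only one base-labile diketone, and gives methyl 3-[2-(4-isopropoxyphenyl)-5,7-dimethoxy-4-oxo-4H-chromen-8-yl]-4-isopropoxybenzoate F1. A Claisen condensation of F1 with lithium enolate 16 (LiHMDS, THF, −78 °C to rt) gives 8-{5-[3-(2-fluoro-4,6-diisopropoxyphenyl)-3-oxopropanoyl]-2-isopropoxyphenyl}-2-(4-isopropoxyphenyl)-5,7-dimethoxy-4H-chromen-4-one F2. A second carbonate treatment closes the unhindered unit 1 to 21.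

2. Step 10, the second condensation.
- What may go wrong: acyl transfer from the electron-rich 4-alkoxybenzoate to the enolate may be slow. Proton exchange, self-condensation of the acetophenone or early loss of fluoride on warming could then take over.
- Fallback, from 7 back to 18: the order of the two condensations is reversed and both are run from acid chlorides at −78 °C. LiOH in THF/H2O saponifies 7, before any diketone is present, to 3-(3-acetyl-2-fluoro-4,6-dimethoxyphenyl)-4-isopropoxybenzoic acid F3. Oxalyl chloride with catalytic DMF gives 3-(3-acetyl-2-fluoro-4,6-dimethoxyphenyl)-4-isopropoxybenzoyl chloride F4. F4 is added slowly to an excess of enolate 16 at −78 °C to give 1-[3-(3-acetyl-2-fluoro-4,6-dimethoxyphenyl)-4-isopropoxyphenyl]-3-(2-fluoro-4,6-diisopropoxyphenyl)propane-1,3-dione F5. Full deprotonation of F5 (LiHMDS, 3.3 equiv, THF, −78 °C) and acylation of the more reactive methyl ketone enolate with 9 gives 18.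

3. Step 2, the iodination.
- What may go wrong: site selectivity may be poor, with partial attack at the carbon between the two methoxy groups or at the acetyl methyl group. Attack between the methoxy groups would carry the wrong (6-linked) connectivity through the whole route. The site can be checked at once from the size of the H–F coupling of the remaining ring proton, which is para to fluorine in 3 and ortho to it in the wrong isomer.
- Fallback, from 1 back to 7: the biaryl bond is made before the acetyl group enters. NBS in MeCN at 0 °C brominates 1 at one of its two equivalent positions beside fluorine to give 2-bromo-1-fluoro-3,5-dimethoxybenzene F6. Suzuki–Miyaura coupling of F6 with 6 (Pd(OAc)2, SPhos, K3PO4) gives methyl 3-(2-fluoro-4,6-dimethoxyphenyl)-4-isopropoxybenzoate F7. Friedel–Crafts acetylation with AcOH/(CF3CO)2O, mild enough for the isopropyl ether, should then enter beside fluorine, because the twisted aryl group presses the neighbouring methoxy group onto the other free carbon. This gives 7.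

Further compounds
F1 | step 11 | methyl 3-[2-(4-isopropoxyphenyl)-5,7-dimethoxy-4-oxo-4H-chromen-8-yl]-4-isopropoxybenzoate | COC(=O)c1ccc(OC(C)C)c(-c2c(OC)cc(OC)c3c(=O)cc(-c4ccc(OC(C)C)cc4)oc23)c1
F2 | step 11 | 8-{5-[3-(2-fluoro-4,6-diisopropoxyphenyl)-3-oxopropanoyl]-2-isopropoxyphenyl}-2-(4-isopropoxyphenyl)-5,7-dimethoxy-4H-chromen-4-one | COc1cc(OC)c2c(=O)cc(-c3ccc(OC(C)C)cc3)oc2c1-c1cc(C(=O)CC(=O)c2c(F)cc(OC(C)C)cc2OC(C)C)ccc1OC(C)C
F3 | step 10 | 3-(3-acetyl-2-fluoro-4,6-dimethoxyphenyl)-4-isopropoxybenzoic acid | OC(=O)c1ccc(OC(C)C)c(-c2c(F)c(C(C)=O)c(OC)cc2OC)c1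
F4 | step 10 | 3-(3-acetyl-2-fluoro-4,6-dimethoxyphenyl)-4-isopropoxybenzoyl chloride | ClC(=O)c1ccc(OC(C)C)c(-c2c(F)c(C(C)=O)c(OC)cc2OC)c1
F5 | step 10 | 1-[3-(3-acetyl-2-fluoro-4,6-dimethoxyphenyl)-4-isopropoxyphenyl]-3-(2-fluoro-4,6-diisopropoxyphenyl)propane-1,3-dione | CC(=O)c1c(F)c(-c2cc(C(=O)CC(=O)c3c(F)cc(OC(C)C)cc3OC(C)C)ccc2OC(C)C)c(OC)cc1OC
F6 | step 2 | 2-bromo-1-fluoro-3,5-dimethoxybenzene | COc1cc(F)c(Br)c(OC)c1
F7 | step 2 | methyl 3-(2-fluoro-4,6-dimethoxyphenyl)-4-isopropoxybenzoate | COC(=O)c1ccc(OC(C)C)c(-c2c(F)cc(OC)cc2OC)c1
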